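The runs are calculated for substances that don't exist.

A full yield of complex with one exchanged is impossible in a flask where the same incoming ligand carries it on to complex with two exchanged. The three new flasks differ in their charge of incoming ligand, so the question is how far that charge moves the yield at the stated time.

| flask | starting complex | incoming ligand | leaving ligand | remark | time |
|---|---|---|---|---|---|
| epsilon | 0.035 M | 2 equiv | 7.5 equiv | run made earlier |  |
| Monday's | 0.035 M | 2.00 equiv | 5.00 equiv |  | 3.0 h |
| Tuesday's | 0.035 M | 2.50 equiv | 5.00 equiv |  | 3.0 h |
| Wednesday's | 0.035 M | 4.00 equiv | 5.00 equiv |  | 3.0 h |

epsilon run (percent of the starting complex charged)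

| time / min | complex with one exchanged / % | complex with two exchanged / % | starting complex / % |
|---|---|---|---|
| 8.00 | 9.6 | 0.5 | 89.8 |
| 20.0 | 19.9 | 0 | 77.5 |
| 40.0 | 33.9 | 1.2 | 65.9 |
| 60.0 | 42.8 | 4.0 | 53.6 |
| 80.0 | 49.2 | 6.4 | 45.0 |
| 120 | 55.0 | 11.0 | 32.8 |

(readings scatter by 1 percentage point)

- final complex with one exchanged, as a percentage of the starting complex charged, for each flask in turn (Monday's, Tuesday's, Wednesday's)

- a reading or a percentage of complex with two exchanged counts all its forms, free or not
- no earlier run changes the charge of incoming ligand; that part of a forecast is a guess
- no earlier run changes the charge of leaving ligand; that part of a forecast is a guess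

In the epsilon run the second exchange looks slow, with complex with two exchanged at 1.2% after 40.0 min. Yet from 80.0 min to 120 min it gains 4.6 percentage points while starting complex loses 12 points, a share of 37.7%.

The two numbers fit if each exchange is taken as first order in [incoming ligand], an assumption that no earlier run tests. That concentration then cancels, and the second rate over the first is S[complex with one exchanged]/[starting complex]. S is the selectivity factor, the ratio of the two rate constants. At 120 min in the epsilon run complex with one exchanged stands higher than starting complex, so a step with a smaller rate constant can take that share. The last interval gives the reading S = 0.282, rough with a scatter of 1 point on each reading.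

With x the fraction of starting complex left, the yield of complex with one exchanged is (x^S − x)/(1 − S). With that reading of S the curve peaks at 60.9% when x is 17.1%. On the same assumption the charge moves x along the curve, not the curve itself.

In a rough reckoning separate from the forecast, ln x is scaled from the epsilon run by charge times time, and leaving ligand is guessed to do nothing. For Monday's, Tuesday's and Wednesday's flasks in turn that gives x = 18.8%, 12.4% and 3.53%, hence estimated yields of 60.7%, 60.0% and 49.3%.

The forecast differs, with 59%, 56% and 40%, the last being “past the maximum, about 40%, and the most uncertain”.

The flasks give 61.6%, 62.6% and 53.8%.

    starting complex + incoming ligand → leaving ligand + complex with one exchanged (k = 10.4 /M/h)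
    complex with one exchanged + incoming ligand → leaving ligand + complex with two exchanged (k = 2.65 /M/h)
    complex with two exchanged + incoming ligand ⇌ idle adduct, settled at all times (K = 14.5 /M)
    crystals ⇌ complex with two exchanged, rate k4*(cs4 - [complex with two exchanged]) while solid is left; crystals form when [complex with two exchanged] > cs4 (solubility = 11.0 mM, k = 17.6 /h)

Wednesday's flask stands 14 points above the forecast. It ends with 4.03% of its starting complex left, which is less than the reckoned peak position. Put into the curve with S, that amount gives 50.7% for Wednesday's flask. Monday's flask ends with 22.2% left, and the same curve gives 60.2% there.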